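## The problem

The target **9** is a flavanone. The phloroglucinol ring A is fused to the dihydropyranone ring C, and C2 of ring C carries ring B, a phenyl ring whose para oxygen bears a geranyl group. The only stereocentre is C2 (S); nothing else in the molecule can direct it, so it must be set by a chiral catalyst or reagent, ideally in the step that closes ring C. Once the C4 ketone is present this centre is fragile. It is benzylic, α to the ring oxygen and β to the carbonyl, so base opens ring C by retro-oxa-Michael reaction to the achiral 2'-hydroxychalcone, and strong acid can ionise the C2–O1 bond with help from the para-alkoxy group. The geranyl aryl ether is an allylic ether with two trisubstituted olefins; this rules out hydrogenolysis, strong protic or Lewis acid at ambient temperature, zerovalent palladium and electrophilic oxidants late in the route. The three phenolic oxygens must be told apart (O4' geranylated, O5 and O7 free). This is simplest if ring B arrives with its geranyl group and ring A with silyl ethers, which leave under mild, non-basic, non-reductive conditions. The enabling feature is that O1, C8a, C4a and C4 are the heterodiene of an ortho-quinone methide that a 2-hydroxybenzaldehyde of the phloroglucinol series forms on O-protonation (C4 is the formyl carbon, stabilised by the oxygens at C5 and C7), while C2–C3 with ring B is the double bond of a para-alkoxystyrene polarised in the complementary sense. The C4 oxygen of the flavanone is then the aldehyde oxygen, one oxidation level below the ketone.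

## Retrosynthesis

**9 to 8 (O–Si bonds at O5 and O7).** The last operation should be the mildest in the route, because C2 is most fragile in the free flavanone. The two phenols are traced back to the bis(tert-butyldimethylsilyl) ether **8**. Silyl ethers are preferred over benzyl ethers (hydrogenolysis would saturate the chain), acetals (protic acid endangers the geranyl ether) and esters (basic cleavage opens ring C). The forward step must be a buffered, non-basic fluoride cleavage.

**8 to 7 (oxidation level at C4, no skeletal bond cut).** The ketone is traced back to the secondary benzylic carbinol of the flavan-4-ol **7**. This is the oxidation level that a union of an aldehyde with an alkene delivers, and no comparable cycloaddition enters at the ketone level. The price is one oxidation; the gain is that the C4 configuration of **7** is erased and need not be controlled. The forward reaction must be neutral: it must not ionise the electron-rich benzylic carbinol, must leave the olefins alone and must not form an alkoxide, which could pull a silyl group over from O5.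

**7 to 2 and 6 (C3–C4 and O1–C2 cut together).** This double cut splits **7** into the salicylaldehyde **2** and the styrene **6**. Both are achiral, of nearly equal size and one or two steps from commercial materials. Cutting O1–C2 alone leads to a reversible, base-mediated ring closure that is hard to render enantioselective. Cutting C4–C4a or C3–C4 alone gives linear sequences in which the stereocentre must be made first and then carried through harsh ring closures. The double cut forms ring C, two skeletal bonds and C2 in one catalytic event. The forward reaction must meet four demands:
- Regiochemistry: the polarity of both partners provides it.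
- C2 configuration: a chiral acid must select the face of the styrene-derived cation to which O1 adds.
- Chemoselectivity: the styrene must react in preference to the two olefins of the chain.
- Product survival: the acid-labile product must outlast the catalyst.

The design is hardened on three points. **2** carries exactly one free hydroxyl, the chelated one that becomes O1. The styrene is kept at low concentration. The acid is quenched cold.

**2 to 1 (two O–Si bonds).** The aldehyde **2** comes from 2,4,6-trihydroxybenzaldehyde **1**. Its two ortho hydroxyls are equivalent, so bis-silylation at the para and one ortho oxygen can give only one constitution, and the remaining hydroxyl is protected from a third silylation by its hydrogen bond to the formyl oxygen.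

**6 to 5 to 3 and 4 (the C=C bond, then the O–C bond).** The vinyl group of **6** is traced to the aldehyde **5** by methylenation. **5** is traced to 4-hydroxybenzaldehyde **3** and geranyl bromide **4** by an ether synthesis. Installing the geranyl group first removes any later need to distinguish O4' from O5 and O7.

## Roads not taken

**Alternative 1: umpolung closure at C3–C4.**
- Cut: C3–C4 alone.
- Forward key step: an alkyllithium base deprotonates the dithiane carbon (the future C4) of 2-{2-[(1S)-3-chloro-1-(4-geranyloxyphenyl)propoxy]-4,6-bis(methoxymethoxy)phenyl}-1,3-dithiane A2. The carbanion displaces the primary chloride in a 6-exo-tet closure to give the flavanone dithioketal A1.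
- Merits: every step is of a known type, C2 is in place before ring closure and takes no part in it, and the closure is an irreversible alkylation. On reliability of the individual steps this road is better than the chosen one.
- Weak points: the stereocentre of A2 is a para-alkoxybenzylic aryl ether, which would most plausibly be made by Mitsunobu inversion with a hindered phenol; such alcohols ionise, so the inversion leaks. The closure puts an alkyllithium next to a benzylic α-oxy C–H and to acetal groups that direct ortho-metalation. Unmasking the ketone of A1 needs thiophilic metal salts, alkylating agents or electrophilic oxidants in the presence of two trisubstituted olefins and a phloroglucinol ring. Acetal removal then needs protic acid beside the geranyl ether. The sequence runs to about ten steps.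
- Comparison: the chosen plan offers six steps, no strong base and a single mild deprotection, at the price of an untested key step.

**Alternative 2: carbonylative three-component assembly of the flavone.**
- Cut: C4a–C4, C4–C3 and O1–C2, with C4 from the carbonylating atmosphere.
- Forward key step: PdCl2(PPh3)2 with a secondary amine joins 2-iodo-3,5-bis(triisopropylsilyloxy)phenol A4, 1-ethynyl-4-(geranyloxy)benzene A5 and one carbonyl carbon to an ynone. The phenol oxygen then adds at C2 to give 4'-(geranyloxy)-5,7-bis(triisopropylsilyloxy)flavone A3.
- Merits: it is the most convergent assembly of the skeleton, the palladium chemistry is robust, and A3 has no acid- or base-labile centre. In bond construction it is more dependable than the chosen key step.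
- Weak points: A3 is flat at C2, so the only stereochemical problem of the target is postponed. It would need an enantioselective 1,4-reduction of a 5,7-dioxygenated flavone, a poor hydride acceptor, that spares two trisubstituted olefins and an allylic ether and stops before the flavan-4-ol. Hydrogenation is excluded by the chain. The ynone can also close in the five-membered mode, and A4 needs a regioselective iodination.
- Comparison: the chosen plan forms C2 in the step that closes ring C.

**Alternative 3: Friedel–Crafts closure at C4–C4a.**
- Cut: C4–C4a alone.
- Forward key step: (3S)-3-[3,5-bis(tert-butyldimethylsilyloxy)phenoxy]-3-[4-(geranyloxy)phenyl]propanoic acid A7 is converted to its acyl chloride and then, with AgOTf and a hindered pyridine, to the acyl triflate. This acylates the ortho carbon of ring A to give the silylated flavanone A6, which is the same substance as **8**.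
- Merits: it arrives at the ketone oxidation level with no redox step, and the local symmetry of ring A removes any regiochemical question. In both respects it is better than the chosen plan, which needs an oxidation.
- Weak points: the stereocentre of A7 is a para-alkoxybenzylic aryl ether β to the activated acyl group. Acyl triflate formation invites loss of the aryloxy group (elimination to a cinnamoyl derivative) and C–O ionisation, either of which destroys the C2 configuration. The acylating agent also meets the two olefins of the chain. A7 needs the same leaky benzylic etherification as alternative 1, and the sequence has eight or more steps.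
- Comparison: the chosen plan is convergent and creates the stereocentre catalytically during ring closure instead of carrying it through electrophilic activation; it pays with one oxidation and an unproven key step.

Key step: step 4

Remark on the chemistry: which antipode of the confined acid leads to the 2S series cannot be derived from first principles. The catalyst is defined as whichever antipode a first experiment shows to give 2S. Flavanone numbering is used (O1, C2, C3, C4, C4a, C5 to C8, C8a; ring B primed), and "geranyl" means (2E)-3,7-dimethylocta-2,6-dien-1-yl.

## Route

Step 1
Reactants: 1 2,4,6-trihydroxybenzaldehyde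
Product: 2 2-hydroxy-4,6-bis(tert-butyldimethylsilyloxy)benzaldehyde
Conditions: TBSCl (2.1 equiv), imidazole (4.5 equiv), DMF, 0 °C
Reagents that add atoms: tert-butyldimethylsilyl chloride, CC(C)(C)[Si](C)(C)Cl
Why: Silyl ether formation on phenols; the para hydroxyl and the non-chelated ortho hydroxyl react, after which the last hydroxyl is locked in a hydrogen bond to the formyl oxygen and is the least nucleophilic, and because the two ortho hydroxyls of 1 are equivalent only one bis-silyl ether can form.

Step 2
Reactants: 3 4-hydroxybenzaldehyde; 4 geranyl bromide, (2E)-1-bromo-3,7-dimethylocta-2,6-diene
Product: 5 4-(geranyloxy)benzaldehyde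
Conditions: K2CO3, acetone, reflux
Reagents that add atoms: none
Why: Williamson ether synthesis; the phenoxide of 3 displaces the primary allylic bromide by direct substitution, so that the E olefin is retained and no allylic transposition is expected.

Step 3
Reactants: 5 4-(geranyloxy)benzaldehyde
Product: 6 1-ethenyl-4-(geranyloxy)benzene
Conditions: Ph3PCH3Br, KOt-Bu, THF, 0 °C to rt
Reagents that add atoms: methyltriphenylphosphonium bromide, C[P+](c1ccccc1)(c1ccccc1)c1ccccc1.[Br-]
Why: Wittig methylenation of a non-enolisable aryl aldehyde with the non-stabilised ylide; the ether and the trisubstituted olefins are inert, and 6 should be freed completely of phosphine oxide and base and kept cold because either would bind the acid of step 4.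

Step 4
Reactants: 2 2-hydroxy-4,6-bis(tert-butyldimethylsilyloxy)benzaldehyde; 6 1-ethenyl-4-(geranyloxy)benzene
Product: 7 (2S,4S)-5,7-bis(tert-butyldimethylsilyloxy)-4'-(geranyloxy)flavan-4-ol (2,4-cis)
Conditions: imidodiphosphorimidate acid built from two 3,3'-bis[3,5-bis(trifluoromethyl)phenyl]-1,1'-bi-2-naphthol units with N-trifluoromethanesulfonyl groups on both imide nitrogens (C74H33F30N3O8P2S2, 5 mol %, antipode giving 2S), 5 Å molecular sieves, CHCl3, −50 °C, 2 (1.3 equiv), slow addition of 6; then Et3N, −50 °C
Reagents that add atoms: none
Why: Proposed new method: the acid protonates the formyl oxygen of 2 and so generates the O-protonated 2-hydroxy ortho-quinone methide, a benzylic oxocarbenium ion stabilised by the silyloxy groups at the future C5 and C7 and held as a contact ion pair with the chiral imidodiphosphorimidate anion; the CH2 terminus of 6 attacks the formyl carbon (C3–C4), and the para-alkoxybenzylic cation that develops at C2 is captured within the ion pair by the phenolic oxygen (O1–C2), a strongly asynchronous inverse-electron-demand oxa-(4+2) cycloaddition in which all atoms of both partners end up in 7. The closest known reaction types are the achiral acid-promoted (4+2) annulation of salicylaldehydes with styrenes to 2,4-cis-4-alkoxyflavans, chiral phosphoric acid-catalysed cycloadditions of ortho-quinone methides with styrenes, and imidodiphosphorimidate-catalysed hetero-Diels–Alder reactions of aldehydes with dienes; the direct enantioselective union of a free salicylaldehyde with a styrene to a flavan-4-ol has not been shown. Ring C closes by intermolecular (4+2) annulation, its second bond by six-membered collapse of the phenol oxygen onto the benzylic cation through a half-chair with the C2 aryl group equatorial. C2 is under catalyst control: the anion pocket must present to O1 the face of the styrene-derived cation that gives 2S, and a tight ion pair in a weakly polar solvent at low temperature is relied on to make closure faster than rotation or dissociation. C4 is under substrate control only, the 2,4-cis (4S) arrangement with a pseudo-equatorial hydroxyl being expected by analogy with the alkoxyflavan series; a C4 epimer of the 2S series is equally useful because step 5 erases this centre, whereas any 2R isomer would lower the enantiomeric purity of 8. The step needs regioselectivity, secured by the matched polarity of the partners (nucleophilic CH2 to electrophilic C4, positive charge at the carbon bearing the donor-substituted ring B), and chemoselectivity for the styrene over the two trisubstituted olefins and the allylic ether of the chain, secured by the much higher nucleophilicity of the alkoxystyrene, the low temperature and the levelling of the acid by the basic carbonyl of 2. Slow addition of 6 to an excess of 2 keeps cationic styrene oligomerisation down, the confined pocket disfavours re-entry of the bulky product, and the cold amine quench prevents ionisation of the C4 carbinol of 7 on warming.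

Step 5
Reactants: 7 (2S,4S)-5,7-bis(tert-butyldimethylsilyloxy)-4'-(geranyloxy)flavan-4-ol
Product: 8 (2S)-5,7-bis(tert-butyldimethylsilyloxy)-4'-(geranyloxy)flavanone
Conditions: activated MnO2 (excess), CH2Cl2, rt
Reagents that add atoms: none
Why: MnO2 oxidation of a benzylic alcohol; the reagent is neutral and releases no acid that could ionise C4, generates no alkoxide that could draw a silyl group from O5, and leaves isolated olefins, the allylic ether and the silyl ethers alone; both C4 epimers converge on one ketone and C2 is not touched.

Step 6
Reactants: 8 (2S)-5,7-bis(tert-butyldimethylsilyloxy)-4'-(geranyloxy)flavanone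
Product: 9 (2S)-5,7-dihydroxy-4'-(geranyloxy)flavanone (the target)
Conditions: HF·pyridine, pyridine, THF, 0 °C to rt
Reagents that add atoms: none
Why: Fluoride cleavage of aryl silyl ethers; the pyridine-buffered reagent is not basic, so ring C should not open to the chalcone and C2 should keep its configuration, and it is too weak an acid to ionise the geranyl ether or to add to the olefins.

## Compound list

1 | 2,4,6-trihydroxybenzaldehyde | O=Cc1c(O)cc(O)cc1O | starting material
2 | 2-hydroxy-4,6-bis(tert-butyldimethylsilyloxy)benzaldehyde | O=Cc1c(O)cc(O[Si](C)(C)C(C)(C)C)cc1O[Si](C)(C)C(C)(C)C | intermediate
3 | 4-hydroxybenzaldehyde | O=Cc1ccc(O)cc1 | starting material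
4 | geranyl bromide, (2E)-1-bromo-3,7-dimethylocta-2,6-diene | CC(C)=CCC/C(C)=C/CBr | starting material
5 | 4-{[(2E)-3,7-dimethylocta-2,6-dien-1-yl]oxy}benzaldehyde | CC(C)=CCC/C(C)=C/COc1ccc(C=O)cc1 | intermediate
6 | 1-ethenyl-4-{[(2E)-3,7-dimethylocta-2,6-dien-1-yl]oxy}benzene | CC(C)=CCC/C(C)=C/COc1ccc(C=C)cc1 | intermediate
7 | (2S,4S)-5,7-bis[(tert-butyldimethylsilyl)oxy]-2-(4-{[(2E)-3,7-dimethylocta-2,6-dien-1-yl]oxy}phenyl)-3,4-dihydro-2H-chromen-4-ol (2,4-cis) | CC(C)=CCC/C(C)=C/COc1ccc([C@@H]2C[C@H](O)c3c(O[Si](C)(C)C(C)(C)C)cc(O[Si](C)(C)C(C)(C)C)cc3O2)cc1 | intermediate
8 | (2S)-5,7-bis[(tert-butyldimethylsilyl)oxy]-2-(4-{[(2E)-3,7-dimethylocta-2,6-dien-1-yl]oxy}phenyl)-2,3-dihydro-4H-chromen-4-one | CC(C)=CCC/C(C)=C/COc1ccc([C@@H]2CC(=O)c3c(O[Si](C)(C)C(C)(C)C)cc(O[Si](C)(C)C(C)(C)C)cc3O2)cc1 | intermediate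
9 | (2S)-2-(4-{[(2E)-3,7-dimethylocta-2,6-dien-1-yl]oxy}phenyl)-5,7-dihydroxy-2,3-dihydro-4H-chromen-4-one | CC(C)=CCC/C(C)=C/COc1ccc([C@@H]2CC(=O)c3c(O)cc(O)cc3O2)cc1 | target

## Step count and risks

Total: 6 steps. Longest linear sequence: 5 steps (3 to 5 to 6 to 7 to 8 to 9).

**Step 4 (key step, Proposed new method).**
- What may go wrong:
  - Poor enantiofacial discrimination at C2, because the bond that fixes C2 forms second, from a benzylic cation that can rotate if the ion pair loosens.
  - Loss of material to acid-driven side processes: cationic oligomerisation of the electron-rich styrene, and re-ionisation of the product at C4 followed by elimination or capture by a second styrene.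
  - Ionisation of the O1–C2 bond of the product, which would erode its enantiomeric purity.
  - Low reactivity of the donor-rich aldehyde at the temperature needed for selectivity.
  - The enantiomeric purity is to be read on 8, where the C4 epimers have converged.
- Fallback (known chemistry): enantioselective conjugate addition of an arylboronic acid to a chromone. It sets out from 4 and comes back at 8.
  - 4 is coupled with 4-bromophenol (K2CO3, acetone) to give 1-bromo-4-(geranyloxy)benzene F1.
  - Bromine–lithium exchange (n-BuLi, THF, −78 °C), B(Oi-Pr)3 and a mild aqueous NH4Cl work-up give [4-(geranyloxy)phenyl]boronic acid F2.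
  - Commercial 5,7-dihydroxy-4H-chromen-4-one is silylated (TBSOTf, 2,6-lutidine, CH2Cl2) to 5,7-bis(tert-butyldimethylsilyloxy)-4H-chromen-4-one F3.
  - F2 is added to F3 with Pd(OCOCF3)2 (divalent palladium) and the antipode of 4-tert-butyl-2-(pyridin-2-yl)-4,5-dihydrooxazole that gives the 2S series (NH4PF6, water, 1,2-dichloroethane, 40 °C). This should give 8 directly, after which step 6 follows unchanged.
  - This fallback is comparable in length. It is held in reserve because its own key step must overcome a donor-rich acceptor with a substituent peri to the carbonyl, and because it needs a costlier chromone.

**Step 5 (oxidation).**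
- What may go wrong: acid- or surface-promoted ionisation of the C4 carbinol (dehydration, oligomerisation) while 7 is isolated or while it sits on the solid oxidant, and slow turnover because the carbinol is flanked by the C5 silyloxy group. Oxidations that pass through an alkoxide are excluded because they invite silyl migration from O5 to O4.
- Fallback: it sets out from 7 and comes back at 8. 7 is not purified; the amine-quenched solution of step 4 is filtered cold through basic alumina, concentrated without warming and oxidised at once in solution with Dess–Martin periodinane and pyridine in CH2Cl2 at 0 °C. The labile carbinol then never meets silica or an oxide surface. This fallback makes no new compound, F0.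

**Step 6 (desilylation).**
- What may go wrong: slow cleavage of the C7 silyl ether under the buffered reagent, which would tempt longer exposure or a more acidic medium and so put the geranyl ether and the C2–O1 bond at risk of ionisation.
- Fallback: a staged, fluoride-free solvolysis that sets out from 8 and comes back at 9.
  - Pyridinium p-toluenesulfonate in MeOH/CH2Cl2 at rt should remove only the C5 silyl ether, which is activated by the neighbouring carbonyl, giving (2S)-7-(tert-butyldimethylsilyloxy)-4'-(geranyloxy)-5-hydroxyflavanone F4.
  - The remaining C7 silyl ether, a vinylogous silyl ester, is then methanolysed with a catalytic amount of K2CO3 in MeOH at −20 °C and quenched with AcOH before ring C can open.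

**Step 3 (methylenation).**
- What may go wrong: the Wittig reaction itself is dependable. The risk is carry-over of Lewis-basic phosphine oxide and base into 6, where they would neutralise the 5 mol % acid of step 4, together with oligomerisation of the styrene on acidic silica during the purification needed to remove them.
- Fallback: a phosphorus-free access that sets out from 4 and comes back at 6. Commercial 4-acetoxystyrene is saponified in the flask (KOH, DMSO, rt) to the potassium salt of 4-ethenylphenol F5, which is alkylated with 4 in the same flask. 6 can then be made fresh, in one operation, immediately before the key step.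

## Further compounds

F1 | step 4 | 1-bromo-4-{[(2E)-3,7-dimethylocta-2,6-dien-1-yl]oxy}benzene | CC(C)=CCC/C(C)=C/COc1ccc(Br)cc1
F2 | step 4 | (4-{[(2E)-3,7-dimethylocta-2,6-dien-1-yl]oxy}phenyl)boronic acid | CC(C)=CCC/C(C)=C/COc1ccc(B(O)O)cc1
F3 | step 4 | 5,7-bis[(tert-butyldimethylsilyl)oxy]-4H-chromen-4-one | O=c1ccoc2cc(O[Si](C)(C)C(C)(C)C)cc(O[Si](C)(C)C(C)(C)C)c12
F0 | step 5 | none | none
F4 | step 6 | (2S)-7-[(tert-butyldimethylsilyl)oxy]-2-(4-{[(2E)-3,7-dimethylocta-2,6-dien-1-yl]oxy}phenyl)-5-hydroxy-2,3-dihydro-4H-chromen-4-one | CC(C)=CCC/C(C)=C/COc1ccc([C@@H]2CC(=O)c3c(O)cc(O[Si](C)(C)C(C)(C)C)cc3O2)cc1
F5 | step 3 | 4-ethenylphenol | C=Cc1ccc(O)cc1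
A1 | alternative 1 | (2S)-4'-(geranyloxy)-5,7-bis(methoxymethoxy)flavanone propane-1,3-diyl dithioketal | CC(C)=CCC/C(C)=C/COc1ccc([C@@H]2CC3(SCCCS3)c3c(OCOC)cc(OCOC)cc3O2)cc1
A2 | alternative 1 | 2-{2-[(1S)-3-chloro-1-(4-{[(2E)-3,7-dimethylocta-2,6-dien-1-yl]oxy}phenyl)propoxy]-4,6-bis(methoxymethoxy)phenyl}-1,3-dithiane | CC(C)=CCC/C(C)=C/COc1ccc([C@H](CCCl)Oc2cc(OCOC)cc(OCOC)c2C2SCCCS2)cc1
A3 | alternative 2 | 4'-(geranyloxy)-5,7-bis(triisopropylsilyloxy)flavone | CC(C)=CCC/C(C)=C/COc1ccc(-c2cc(=O)c3c(O[Si](C(C)C)(C(C)C)C(C)C)cc(O[Si](C(C)C)(C(C)C)C(C)C)cc3o2)cc1
A4 | alternative 2 | 2-iodo-3,5-bis(triisopropylsilyloxy)phenol | Oc1cc(O[Si](C(C)C)(C(C)C)C(C)C)cc(O[Si](C(C)C)(C(C)C)C(C)C)c1I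
A5 | alternative 2 | 1-ethynyl-4-{[(2E)-3,7-dimethylocta-2,6-dien-1-yl]oxy}benzene | CC(C)=CCC/C(C)=C/COc1ccc(C#C)cc1
A6 | alternative 3 | (2S)-5,7-bis(tert-butyldimethylsilyloxy)-4'-(geranyloxy)flavanone | CC(C)=CCC/C(C)=C/COc1ccc([C@@H]2CC(=O)c3c(O[Si](C)(C)C(C)(C)C)cc(O[Si](C)(C)C(C)(C)C)cc3O2)cc1
A7 | alternative 3 | (3S)-3-[3,5-bis(tert-butyldimethylsilyloxy)phenoxy]-3-(4-{[(2E)-3,7-dimethylocta-2,6-dien-1-yl]oxy}phenyl)propanoic acid | CC(C)=CCC/C(C)=C/COc1ccc([C@H](CC(=O)O)Oc2cc(O[Si](C)(C)C(C)(C)C)cc(O[Si](C)(C)C(C)(C)C)c2)cc1
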